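**Retrosynthetic overview**
1. Target 30 ⇐ methyl lactol ether 28 (acetal hydrolysis and lactol oxidation, last step); the lactone carbons C11–C13 travel at the lactol oxidation level, and the C3 isovalerate replaces a silyl ether late.
2. Key disconnection C7–C11: 26 ⇐ 2-bromoallyl mixed acetal 18 on O6 of a ten-membered 7,8-epoxy alcohol; Br/Li exchange, 5-exo-tet opening of the oxirane at C7 with inversion, and acylation of the freed C8 alkoxide by epoxyangeloyl chloride 23 in the same flask.
3. Enabling feature: in the five-membered lactone ring (O6, C12, C11, C7, C6) C11 sits on C7 anti to the C8–O bond of the ten-membered ring and next to the oxygen-bearing C6, so C7/C8 can be stored as a trans-oxirane fused to the carbocycle and C11 delivered from O6.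
4. Ten-membered carbocycle: Nozaki–Hiyama–Kishi closure of C5–C6 (Z-iodoalkene onto epoxy aldehyde 15); chain from a vinylogous Mukaiyama aldol (C2–C3, sets C3 and E-C1=C10), a copper-mediated allyl–alkynyl coupling (C8–C9), and Sharpless (C7, C8) and Shi (C1, C10) epoxidations.
5. Ring order: 7,8-oxirane, 1,10-oxirane, ten-membered ring, five-membered oxygen ring (key step), lactone carbonyl last; the side-chain oxirane arrives in 23.

Key step: step 19

Remark (naming): ring compounds carry germacrane numbering (ring C1–C10, C14 on C10, C15 on C4, C11–C13 the lactone unit); "11,12,13-trinorgermacrane" is the 4,10-dimethylcyclodecane core.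
Remark (descriptors): the CIP label at C7 is R in 13, 14 and 16 and S in 15 and 18 only because substituent priorities change; the geometry at C7 is untouched until step 19.
Assumption (step 4): the (S,S)-bisphosphoramide is taken to be the enantiomer that directs the dienolate to the Si face of aldehyde 4; if the sense is the opposite, its enantiomer is used.

**Route**

Step 1
Reactants: 1 prop-2-yn-1-ol (propargyl alcohol)
Product: 3 (Z)-3-iodo-2-methylprop-2-en-1-ol, via alkenylmagnesium alkoxide 2 (not isolated)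
Conditions: MeMgBr (3 equiv), CuI (10 mol %), THF/Et2O, −10 °C → rt; then I2, −78 → 0 °C
Reagents that add atoms: methylmagnesium bromide C[Mg]Br; iodine II
Why: Copper-catalysed carbomagnesiation of the magnesium propargyl alkoxide puts methyl on the internal carbon and magnesium on the terminal carbon cis to CH2O (five-membered chelate 2), and iodinolysis with retention gives the Z-iodoalkene that becomes C4=C5 with C15.

Step 2
Reactants: 3 (Z)-3-iodo-2-methylprop-2-en-1-ol
Product: 4 (Z)-3-iodo-2-methylprop-2-enal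
Conditions: MnO2 (excess), CH2Cl2, rt
Reagents that add atoms: none
Why: Allylic alcohol oxidation with MnO2 is neutral and heterogeneous and should not isomerise the Z-iodoalkene.

Step 3
Reactants: 5 ethyl (E)-2-methylbut-2-enoate (ethyl tiglate)
Product: 6 tert-butyl[(1-ethoxy-2-methylbuta-1,3-dien-1-yl)oxy]dimethylsilane
Conditions: LiN(i-Pr)2, DMPU, THF, −78 °C; TBSCl
Reagents that add atoms: tert-butyldimethylsilyl chloride CC(C)(C)[Si](C)(C)Cl
Why: γ-Deprotonation of the enoate and O-silylation give the extended silyl dienolate (silyl ketene acetal formation).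

Step 4
Reactants: 4 (Z)-3-iodo-2-methylprop-2-enal; 6 silyl dienolate
Product: 7 ethyl (2E,5S,6Z)-5-hydroxy-7-iodo-2,6-dimethylhepta-2,6-dienoate
Conditions: SiCl4 (1.1 equiv), (S,S)-bisphosphoramide from N,N'-dimethyl-1,1'-binaphthyl-2,2'-diamine (5 mol %), i-Pr2NEt (cat.), CH2Cl2, −78 °C; aq. NaHCO3/KF
Reagents that add atoms: none
Why: Lewis-base-catalysed vinylogous Mukaiyama aldol addition, in which the phosphoramide-bound trichlorosilyl cation activates the enal, the dienolate attacks through its γ-carbon on the Si face to set C3 (5S in 7), and the open transition state gives the E-trisubstituted enoate (later C1=C10).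

Step 5
Reactants: 7 hydroxy ester
Product: 8 ethyl (2E,5S,6Z)-7-iodo-2,6-dimethyl-5-(triethylsilyloxy)hepta-2,6-dienoate
Conditions: TESCl, imidazole, DMF, 0 °C
Reagents that add atoms: chlorotriethylsilane CC[Si](Cl)(CC)CC
Why: Standard silylation protects the C3 hydroxyl for the hydride and organolithium steps that follow.

Step 6
Reactants: 8 silyl ether ester
Product: 9 (2E,5S,6Z)-7-iodo-2,6-dimethyl-5-(triethylsilyloxy)hepta-2,6-dien-1-ol
Conditions: i-Bu2AlH (2.5 equiv), CH2Cl2, −78 °C; aq. Rochelle salt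
Reagents that add atoms: none
Why: 1,2-Reduction of the conjugated ester by i-Bu2AlH gives the allylic alcohol at a temperature at which the alkenyl iodide is inert.

Step 7
Reactants: 9 allylic alcohol
Product: 10 (1Z,3S,5E)-7-bromo-1-iodo-2,6-dimethyl-3-(triethylsilyloxy)hepta-1,5-diene
Conditions: CBr4, PPh3, 2,6-lutidine (cat.), CH2Cl2, 0 °C
Reagents that add atoms: carbon tetrabromide BrC(Br)(Br)Br
Why: The Appel reaction converts the primary allylic alcohol into the bromide without allylic transposition.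

Step 8
Reactants: 10 allylic bromide; 1 prop-2-yn-1-ol
Product: 11 (5E,8S,9Z)-10-iodo-5,9-dimethyl-8-(triethylsilyloxy)deca-5,9-dien-2-yn-1-ol
Conditions: CuI, K2CO3, NaI, DMF, rt
Reagents that add atoms: none
Why: Copper-mediated alkynylation, in which the copper acetylide of 1 displaces the primary allylic bromide (SN2, iodide-assisted), forges C8–C9 as a skipped enyne.

Step 9
Reactants: 11 enynol
Product: 12 (2E,5E,8S,9Z)-10-iodo-5,9-dimethyl-8-(triethylsilyloxy)deca-2,5,9-trien-1-ol
Conditions: NaAlH2(OCH2CH2OMe)2, THF, 0 °C; aq. Rochelle salt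
Reagents that add atoms: none
Why: Alkoxide-directed trans-hydroalumination of the propargylic alcohol and protonolysis give the E-allylic alcohol (C7=C8), the low temperature being chosen to spare the alkenyl iodide.

Step 10
Reactants: 12 dienol
Product: 13 [(2R,3R)-3-[(2E,5S,6Z)-7-iodo-2,6-dimethyl-5-(triethylsilyloxy)hepta-2,6-dien-1-yl]oxiran-2-yl]methanol
Conditions: Ti(OiPr)4 (10 mol %), D-(−)-diisopropyl tartrate (12 mol %), t-BuOOH, 4 Å MS, CH2Cl2, −20 °C
Reagents that add atoms: tert-butyl hydroperoxide CC(C)(C)OO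
Why: Sharpless asymmetric epoxidation epoxidises only the allylic alcohol alkene, and the D-(−)-tartrate catalyst sets C7 and C8 as the (2R,3R)-epoxy alcohol by reagent control.

Step 11
Reactants: 13 epoxy alcohol
Product: 14 [(2R,3R)-3-{[(2R,3R)-3-[(2S,3Z)-4-iodo-3-methyl-2-(triethylsilyloxy)but-3-en-1-yl]-2-methyloxiran-2-yl]methyl}oxiran-2-yl]methanol
Conditions: D-fructose-derived ketone catalyst (0.3 equiv), Oxone (2KHSO5·KHSO4·K2SO4), K2CO3, Bu4NHSO4, MeCN/dimethoxymethane/aq. borate buffer pH 10.5, 0 °C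
Reagents that add atoms: potassium peroxymonosulfate [K+].[O-]S(=O)(=O)OO
Why: Shi epoxidation, in which the chiral dioxirane attacks the electron-rich E-trisubstituted alkene through the spiro transition state, sets C1 and C10 (R,R) by catalyst control and leaves the hindered Z-iodoalkene.

Step 12
Reactants: 14 diepoxy alcohol
Product: 15 (2S,3R)-3-{[(2R,3R)-3-[(2S,3Z)-4-iodo-3-methyl-2-(triethylsilyloxy)but-3-en-1-yl]-2-methyloxiran-2-yl]methyl}oxirane-2-carbaldehyde
Conditions: Dess–Martin periodinane, NaHCO3, CH2Cl2, 0 °C → rt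
Reagents that add atoms: none
Why: Buffered Dess–Martin oxidation gives the α,β-epoxy aldehyde without opening either oxirane.

Step 13
Reactants: 15 iodo epoxy aldehyde
Product: 16 (1R,3S,4Z,6R,7R,8R,10R)-1,10:7,8-diepoxy-3-(triethylsilyloxy)-11,12,13-trinorgermacr-4-en-6-ol
Conditions: CrCl2 (10 equiv), NiCl2 (0.1 equiv), DMSO/THF, rt, slow addition to 0.002 M
Reagents that add atoms: none
Why: Nozaki–Hiyama–Kishi reaction, in which zerovalent nickel inserts into the C5–I bond and transmetalation gives a trivalent alkenylchromium that adds to the C6 aldehyde with retention of the Z geometry, closes the ten-membered ring under high dilution, Felkin–Anh attack anti to the C7–O bond being expected to give the 6R (anti) alcohol.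

Step 14
Reactants: 16 macrocyclic epoxy alcohol; 17 1-methoxypropa-1,2-diene (methoxyallene)
Product: 18 (1R,3S,4Z,6R,7S,8R,10R)-6-[(2-bromo-1-methoxyprop-2-en-1-yl)oxy]-1,10:7,8-diepoxy-3-(triethylsilyloxy)-11,12,13-trinorgermacr-4-ene (acetal epimers)
Conditions: NBS, 17 (3 equiv), CH2Cl2, −78 → −20 °C
Reagents that add atoms: N-bromosuccinimide O=C1CCC(=O)N1Br
Why: Cohalogenation of the alkoxyallene, in which bromonium attack on the central allene carbon gives a 2-bromoallyl oxocarbenium ion that the C6 hydroxyl traps (haloacetalisation as for radical haloacetal tethers), installs C11–C13 on O6 at the lactol oxidation level.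

Step 15
Reactants: 19 (Z)-2-methylbut-2-enoic acid (angelic acid)
Product: 20 (Z)-2-methylbut-2-en-1-ol
Conditions: LiAlH4, Et2O, 0 °C → rt
Reagents that add atoms: none
Why: Hydride reduction of the carboxylic acid gives the primary allylic alcohol without isomerising the Z-alkene.

Step 16
Reactants: 20 (Z)-2-methylbut-2-en-1-ol
Product: 21 [(2R,3S)-2,3-dimethyloxiran-2-yl]methanol
Conditions: Ti(OiPr)4, D-(−)-diisopropyl tartrate, t-BuOOH, 4 Å MS, CH2Cl2, −20 °C
Reagents that add atoms: tert-butyl hydroperoxide CC(C)(C)OO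
Why: Sharpless asymmetric epoxidation of the Z-trisubstituted allylic alcohol sets both side-chain stereocentres by reagent control.

Step 17
Reactants: 21 epoxy alcohol
Product: 22 (2S,3S)-2,3-dimethyloxirane-2-carboxylic acid
Conditions: RuCl3·xH2O (cat.), NaIO4, MeCN/EtOAc/H2O, rt
Reagents that add atoms: sodium periodate [Na+].[O-]I(=O)(=O)=O; water O
Why: RuO4 generated in the flask oxidises the primary alcohol through the aldehyde hydrate to the acid and leaves the oxirane.

Step 18
Reactants: 22 epoxy acid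
Product: 23 (2S,3S)-2,3-dimethyloxirane-2-carbonyl chloride
Conditions: 1-chloro-N,N,2-trimethylprop-1-en-1-amine, CH2Cl2, 0 °C; used as solution
Reagents that add atoms: 1-chloro-N,N,2-trimethylprop-1-en-1-amine CC(C)=C(Cl)N(C)C
Why: The α-chloroenamine converts the acid into the acid chloride under neutral conditions that release no HCl, so the oxirane survives.

Step 19
Reactants: 18 bromoallyl mixed acetal; 23 acid chloride
Product: 26 (1R,3S,4Z,6R,7R,8R,10R)-1,10:6,12-diepoxy-12-methoxy-3-(triethylsilyloxy)germacra-4,11(13)-dien-8-yl (2S,3S)-2,3-dimethyloxirane-2-carboxylate (C12 epimers), via alkenyllithium 24 (not isolated), via lithium alkoxide 25 (not isolated)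
Conditions: t-BuLi (2.05 equiv), Et2O/THF, −78 °C; warm to −30 °C; then 23, DMAP (cat.), −78 → 0 °C
Reagents that add atoms: none
Why: Bromine–lithium exchange turns the 2-bromoallyl acetal into alkenyllithium 24, an acrylate α-anion at the lactol oxidation level whose carbanion lobe lies in the plane of the C11=C13 bond; C11 opens the 7,8-oxirane at C7 by intramolecular SN2 attack (C7–C11 bond) to give alkoxide 25, which acid chloride 23 acylates in the same flask. The closest known reaction types are the Parham-type cyclisation of aryl- and alkenyllithiums onto tethered epoxides and the intermolecular opening of epoxides by 2-lithioacrolein acetals used for α-methylene lactones; the tether is the polar counterpart of the haloacetal of radical lactone annulations. The five-membered oxygen ring (O6, C12, C11, C7, C6) closes in the 5-exo-tet mode, the breaking C7–O bond lying outside the new ring, whereas 6-endo attack at C8 would give a six-membered ring over a longer reach. C7 is set by inversion at the oxirane carbon and so follows from the (7R,8R)-oxirane of step 10; the trans ring fusion follows from the anti relation of O6 and the oxirane oxygen fixed in step 13; C8 keeps its C–O bond and is esterified with retention. The step needs the alkenyllithium to cyclise faster than it loses alkoxide by β-elimination and to spare the 1,10-oxirane: the sp2 carbanion is held five atoms from C7 with open backside access, the trisubstituted 1,10-oxirane is remote and inert to organolithiums at −78 °C, and no ester is present until 23 is added.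

Step 20
Reactants: 26 silyl ether
Product: 27 (1R,3S,4Z,6R,7R,8R,10R)-1,10:6,12-diepoxy-3-hydroxy-12-methoxygermacra-4,11(13)-dien-8-yl (2S,3S)-2,3-dimethyloxirane-2-carboxylate (C12 epimers)
Conditions: Bu4NF, AcOH (1:1), THF, 0 °C → rt
Reagents that add atoms: none
Why: Acetic-acid-buffered fluoride cleaves the triethylsilyl ether while the ester, the oxiranes and the acetal are retained.

Step 21
Reactants: 27 C3 alcohol
Product: 28 (1R,3S,4Z,6R,7R,8R,10R)-1,10:6,12-diepoxy-12-methoxy-3-(3-methylbutanoyloxy)germacra-4,11(13)-dien-8-yl (2S,3S)-2,3-dimethyloxirane-2-carboxylate (C12 epimers)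
Conditions: isovaleric anhydride, DMAP (cat.), pyridine, CH2Cl2, 0 °C → rt
Reagents that add atoms: 3-methylbutanoic anhydride CC(C)CC(=O)OC(=O)CC(C)C
Why: DMAP-catalysed acylation of the secondary allylic alcohol installs the isovalerate with retention at C3.

Step 22
Reactants: 28 methyl lactol ether
Product: 30 (1R,3S,4Z,6R,7R,8R,10R)-1,10-epoxy-8-[(2S,3S)-2,3-dimethyloxirane-2-carbonyloxy]-3-(3-methylbutanoyloxy)germacra-4,11(13)-dien-12,6-olide, via lactol 29 (not isolated)
Conditions: PPTS (cat.), acetone/H2O, rt; then Dess–Martin periodinane, NaHCO3, CH2Cl2, rt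
Reagents that add atoms: water O
Why: The allylic mixed acetal ionises readily to an alkoxyallyl cation, so buffered mild acid should hydrolyse it to lactol 29 without opening the oxiranes, and Dess–Martin oxidation of the lactol gives the α-methylene lactone.

**Compound list**
1 | prop-2-yn-1-ol (propargyl alcohol) | C#CCO | starting material
2 | bromomagnesium (Z)-3-(bromomagnesio)-2-methylprop-2-en-1-olate | Br[Mg]/C=C(/C)CO[Mg]Br | intermediate
3 | (Z)-3-iodo-2-methylprop-2-en-1-ol | I/C=C(/C)CO | intermediate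
4 | (Z)-3-iodo-2-methylprop-2-enal | I/C=C(/C)C=O | intermediate
5 | ethyl (E)-2-methylbut-2-enoate (ethyl tiglate) | C/C=C(\C)C(=O)OCC | starting material
6 | tert-butyl[(1-ethoxy-2-methylbuta-1,3-dien-1-yl)oxy]dimethylsilane (ketene acetal geometry not defined) | C=CC(C)=C(OCC)O[Si](C)(C)C(C)(C)C | intermediate
7 | ethyl (2E,5S,6Z)-5-hydroxy-7-iodo-2,6-dimethylhepta-2,6-dienoate | I/C=C(/C)[C@@H](O)C/C=C(\C)C(=O)OCC | intermediate
8 | ethyl (2E,5S,6Z)-7-iodo-2,6-dimethyl-5-(triethylsilyloxy)hepta-2,6-dienoate | I/C=C(/C)[C@@H](O[Si](CC)(CC)CC)C/C=C(\C)C(=O)OCC | intermediate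
9 | (2E,5S,6Z)-7-iodo-2,6-dimethyl-5-(triethylsilyloxy)hepta-2,6-dien-1-ol | I/C=C(/C)[C@@H](O[Si](CC)(CC)CC)C/C=C(\C)CO | intermediate
10 | (1Z,3S,5E)-7-bromo-1-iodo-2,6-dimethyl-3-(triethylsilyloxy)hepta-1,5-diene | I/C=C(/C)[C@@H](O[Si](CC)(CC)CC)C/C=C(\C)CBr | intermediate
11 | (5E,8S,9Z)-10-iodo-5,9-dimethyl-8-(triethylsilyloxy)deca-5,9-dien-2-yn-1-ol | I/C=C(/C)[C@@H](O[Si](CC)(CC)CC)C/C=C(\C)CC#CCO | intermediate
12 | (2E,5E,8S,9Z)-10-iodo-5,9-dimethyl-8-(triethylsilyloxy)deca-2,5,9-trien-1-ol | I/C=C(/C)[C@@H](O[Si](CC)(CC)CC)C/C=C(\C)C/C=C/CO | intermediate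
13 | [(2R,3R)-3-[(2E,5S,6Z)-7-iodo-2,6-dimethyl-5-(triethylsilyloxy)hepta-2,6-dien-1-yl]oxiran-2-yl]methanol | I/C=C(/C)[C@@H](O[Si](CC)(CC)CC)C/C=C(\C)C[C@H]1O[C@@H]1CO | intermediate
14 | [(2R,3R)-3-{[(2R,3R)-3-[(2S,3Z)-4-iodo-3-methyl-2-(triethylsilyloxy)but-3-en-1-yl]-2-methyloxiran-2-yl]methyl}oxiran-2-yl]methanol | I/C=C(/C)[C@@H](O[Si](CC)(CC)CC)C[C@H]1O[C@]1(C)C[C@H]1O[C@@H]1CO | intermediate
15 | (2S,3R)-3-{[(2R,3R)-3-[(2S,3Z)-4-iodo-3-methyl-2-(triethylsilyloxy)but-3-en-1-yl]-2-methyloxiran-2-yl]methyl}oxirane-2-carbaldehyde | I/C=C(/C)[C@@H](O[Si](CC)(CC)CC)C[C@H]1O[C@]1(C)C[C@H]1O[C@@H]1C=O | intermediate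
16 | (1R,3S,4Z,6R,7R,8R,10R)-1,10:7,8-diepoxy-3-(triethylsilyloxy)-11,12,13-trinorgermacr-4-en-6-ol | O[C@@H]1/C=C(/C)[C@@H](O[Si](CC)(CC)CC)C[C@H]2O[C@]2(C)C[C@H]3O[C@@H]31 | intermediate
17 | 1-methoxypropa-1,2-diene (methoxyallene) | C=C=COC | starting material
18 | (1R,3S,4Z,6R,7S,8R,10R)-6-[(2-bromo-1-methoxyprop-2-en-1-yl)oxy]-1,10:7,8-diepoxy-3-(triethylsilyloxy)-11,12,13-trinorgermacr-4-ene (acetal epimers) | C=C(Br)C(OC)O[C@@H]1/C=C(/C)[C@@H](O[Si](CC)(CC)CC)C[C@H]2O[C@]2(C)C[C@H]3O[C@@H]31 | intermediate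
19 | (Z)-2-methylbut-2-enoic acid (angelic acid) | C/C=C(/C)C(=O)O | starting material
20 | (Z)-2-methylbut-2-en-1-ol | C/C=C(/C)CO | intermediate
21 | [(2R,3S)-2,3-dimethyloxiran-2-yl]methanol | OC[C@@]1(C)O[C@H]1C | intermediate
22 | (2S,3S)-2,3-dimethyloxirane-2-carboxylic acid | OC(=O)[C@@]1(C)O[C@H]1C | intermediate
23 | (2S,3S)-2,3-dimethyloxirane-2-carbonyl chloride | ClC(=O)[C@@]1(C)O[C@H]1C | intermediate
24 | alkenyllithium from 18 (lithium in place of bromine) | [Li]C(=C)C(OC)O[C@@H]1/C=C(/C)[C@@H](O[Si](CC)(CC)CC)C[C@H]2O[C@]2(C)C[C@H]3O[C@@H]31 | intermediate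
25 | lithium (1R,3S,4Z,6R,7R,8R,10R)-1,10:6,12-diepoxy-12-methoxy-3-(triethylsilyloxy)germacra-4,11(13)-dien-8-olate | C=C1C(OC)O[C@@H]2/C=C(/C)[C@@H](O[Si](CC)(CC)CC)C[C@H]3O[C@]3(C)C[C@@H](O[Li])[C@@H]12 | intermediate
26 | (1R,3S,4Z,6R,7R,8R,10R)-1,10:6,12-diepoxy-12-methoxy-3-(triethylsilyloxy)germacra-4,11(13)-dien-8-yl (2S,3S)-2,3-dimethyloxirane-2-carboxylate (C12 epimers) | C=C1C(OC)O[C@@H]2/C=C(/C)[C@@H](O[Si](CC)(CC)CC)C[C@H]3O[C@]3(C)C[C@@H](OC(=O)[C@@]3(C)O[C@H]3C)[C@@H]12 | intermediate
27 | (1R,3S,4Z,6R,7R,8R,10R)-1,10:6,12-diepoxy-3-hydroxy-12-methoxygermacra-4,11(13)-dien-8-yl (2S,3S)-2,3-dimethyloxirane-2-carboxylate (C12 epimers) | C=C1C(OC)O[C@@H]2/C=C(/C)[C@@H](O)C[C@H]3O[C@]3(C)C[C@@H](OC(=O)[C@@]3(C)O[C@H]3C)[C@@H]12 | intermediate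
28 | (1R,3S,4Z,6R,7R,8R,10R)-1,10:6,12-diepoxy-12-methoxy-3-(3-methylbutanoyloxy)germacra-4,11(13)-dien-8-yl (2S,3S)-2,3-dimethyloxirane-2-carboxylate (C12 epimers) | C=C1C(OC)O[C@@H]2/C=C(/C)[C@@H](OC(=O)CC(C)C)C[C@H]3O[C@]3(C)C[C@@H](OC(=O)[C@@]3(C)O[C@H]3C)[C@@H]12 | intermediate
29 | (1R,3S,4Z,6R,7R,8R,10R)-1,10:6,12-diepoxy-12-hydroxy-3-(3-methylbutanoyloxy)germacra-4,11(13)-dien-8-yl (2S,3S)-2,3-dimethyloxirane-2-carboxylate (lactol, C12 epimers) | C=C1C(O)O[C@@H]2/C=C(/C)[C@@H](OC(=O)CC(C)C)C[C@H]3O[C@]3(C)C[C@@H](OC(=O)[C@@]3(C)O[C@H]3C)[C@@H]12 | intermediate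
30 | (1R,3S,4Z,6R,7R,8R,10R)-1,10-epoxy-8-[(2S,3S)-2,3-dimethyloxirane-2-carbonyloxy]-3-(3-methylbutanoyloxy)germacra-4,11(13)-dien-12,6-olide (CNP0167461.1) | C=C1C(=O)O[C@@H]2/C=C(/C)[C@@H](OC(=O)CC(C)C)C[C@H]3O[C@]3(C)C[C@@H](OC(=O)[C@@]3(C)O[C@H]3C)[C@@H]12 | target

Total step count: 22. Longest linear sequence: 17 steps (steps 1, 2, 4–14, 19–22).

**Steps most likely to fail**

Step 19 (key step). The alkenyllithium may lose alkoxide by β-elimination to an allenyl ether before it reaches C7, the oxirane opening may be too slow at the temperature the reagent tolerates, or attack may drift to C8. The fallback replaces the polar ring closure by a radical one, sets out from 18 and returns at 26. Compound 18 is treated with Cp2TiCl (made in the flask from Cp2TiCl2 and Mn dust, THF, rt, slow addition). Trivalent titanium opens the 7,8-oxirane by electron transfer, preferentially to the more hindered C7 radical. That radical closes 5-exo onto C11 of the bromoalkene, and β-scission of bromine restores the exocyclic methylene. This should give (1R,3S,4Z,6R,7R,8R,10R)-1,10:6,12-diepoxy-12-methoxy-3-(triethylsilyloxy)germacra-4,11(13)-dien-8-ol F1, with C7 now set by the preference for trans ring fusion and no longer by inversion. F1 is then acylated with 23 (pyridine, DMAP, CH2Cl2) to give 26.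

Step 13. The facial selectivity of the alkenylchromium addition may be poor inside the forming ring, where ring conformation can override the Felkin–Anh preference, and intermolecular coupling competes. The fallback sets the C6 stereocentre by reduction and no longer by C–C bond formation; it sets out from 15 and returns at 16. The cyclisation is run without regard to C6 and should give 16 together with its epimer (1R,3S,4Z,6S,7R,8R,10R)-1,10:7,8-diepoxy-3-(triethylsilyloxy)-11,12,13-trinorgermacr-4-en-6-ol F2. The mixture is oxidised with Dess–Martin periodinane to the single epoxy enone (1R,3S,4Z,7S,8R,10R)-1,10:7,8-diepoxy-3-(triethylsilyloxy)-11,12,13-trinorgermacr-4-en-6-one F3. Chelation-controlled reduction of this α,β-epoxy ketone with Zn(BH4)2 (Et2O, −20 °C), hydride arriving anti to the oxirane C–O bond on the zinc chelate, should return the anti alcohol 16.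

Step 9. The aluminium hydride may remove the alkenyl iodide reductively while it reduces the alkyne. The fallback replaces hydride reduction by trans-hydrosilylation and protodesilylation; it sets out from 11 and returns at 12. Enynol 11 is hydrosilylated with (EtO)3SiH and [Cp*Ru(MeCN)3]PF6 (CH2Cl2, 0 °C → rt; trans addition, silicon on the alkyne carbon distal to the hydroxyl) to give (2Z,5E,8S,9Z)-10-iodo-5,9-dimethyl-3-(triethoxysilyl)-8-(triethylsilyloxy)deca-2,5,9-trien-1-ol F4. Protodesilylation with AgF in aqueous THF/MeOH, which cleaves the alkenyl–Si(OEt)3 bond much faster than a trialkylsilyl ether, should then give 12.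

**Further compounds**
F1 | step 19 | (1R,3S,4Z,6R,7R,8R,10R)-1,10:6,12-diepoxy-12-methoxy-3-(triethylsilyloxy)germacra-4,11(13)-dien-8-ol (C12 epimers) | C=C1C(OC)O[C@@H]2/C=C(/C)[C@@H](O[Si](CC)(CC)CC)C[C@H]3O[C@]3(C)C[C@@H](O)[C@@H]12
F2 | step 13 | (1R,3S,4Z,6S,7R,8R,10R)-1,10:7,8-diepoxy-3-(triethylsilyloxy)-11,12,13-trinorgermacr-4-en-6-ol | O[C@H]1/C=C(/C)[C@@H](O[Si](CC)(CC)CC)C[C@H]2O[C@]2(C)C[C@H]3O[C@@H]31
F3 | step 13 | (1R,3S,4Z,7S,8R,10R)-1,10:7,8-diepoxy-3-(triethylsilyloxy)-11,12,13-trinorgermacr-4-en-6-one | O=C1/C=C(/C)[C@@H](O[Si](CC)(CC)CC)C[C@H]2O[C@]2(C)C[C@H]3O[C@@H]31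
F4 | step 9 | (2Z,5E,8S,9Z)-10-iodo-5,9-dimethyl-3-(triethoxysilyl)-8-(triethylsilyloxy)deca-2,5,9-trien-1-ol | I/C=C(/C)[C@@H](O[Si](CC)(CC)CC)C/C=C(\C)C/C(=C/CO)[Si](OCC)(OCC)OCC
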